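**Retrosynthetic overview**
1. Target 25 ⇐ peracid epoxidation of the E‑4,5‑olefin of ten‑membered keto‑butenolide 24 (from 23 by desilylation).
2. 23 ⇐ key step: palladium‑mediated decarboxylative ring contraction (12 → 10, new C2–C3 bond, loss of CO2) of allyl β‑keto macrolactone 22.
3. 22 ⇐ macrolactonisation (O3–C16) of seco ester 21 ⇐ Mitsunobu esterification (methacrylate, inversion at C8) and Nozaki–Hiyama–Kishi coupling (C7–C8) of iodobutenolide 10 with aldehyde 17.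
4. 10 ⇐ methallyl alcohol, acrolein, methyl propiolate, formaldehyde (cross‑metathesis, asymmetric alkynylation, iodo‑aldol/lactonisation); 17 ⇐ propanal, dimethoxyacetaldehyde, ethyl diazoacetate (anti cross‑aldol, Roskamp homologation).
5. Ring order: butenolide, then 12‑membered lactone, then contraction to the 10‑membered carbocycle, epoxide last.

Assumption: locants C‑1 to C‑15 follow the germacrane numbering of the target (C‑1 ketone, C‑4/C‑5 epoxide, C‑6 lactone oxygen, C‑7=C‑11, C‑12 lactone carbonyl, C‑13 CH2OAc); C‑16 is the extra carboxyl carbon later lost as CO2; TBS = tert‑butyldimethylsilyl.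

**Step 1**
Reactants: 1 2‑methylprop‑2‑en‑1‑ol
Product: 2 tert‑butyldimethyl[(2‑methylprop‑2‑en‑1‑yl)oxy]silane
Conditions: TBSCl, imidazole, DMF, 0 °C to rt
Reagents that add atoms: tert‑butyldimethylsilyl chloride, CC(C)(C)[Si](C)(C)Cl
Why: Standard imidazole‑mediated silyl ether formation on a primary alcohol.

**Step 2**
Reactants: 2 tert‑butyldimethyl[(2‑methylprop‑2‑en‑1‑yl)oxy]silane; 3 acrolein
Product: 4 (2E)‑4‑(TBS‑oxy)‑3‑methylbut‑2‑enal
Conditions: 3 (5 equiv), second‑generation Hoveyda–Grubbs catalyst RuCl2(H2IMes)(=CH‑C6H4‑2‑OiPr) (3 mol%), CH2Cl2, 40 °C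
Reagents that add atoms: none
Why: Olefin cross‑metathesis of a 1,1‑disubstituted olefin with excess acrolein gives the cross product as the thermodynamically preferred E‑enal (the minor Z isomer is removed).

**Step 3**
Reactants: 4 (2E)‑4‑(TBS‑oxy)‑3‑methylbut‑2‑enal; 5 methyl propiolate
Product: 6 methyl (4R,5E)‑7‑(TBS‑oxy)‑4‑hydroxy‑6‑methylhept‑5‑en‑2‑ynoate
Conditions: Me2Zn (3 equiv), (S,S)‑ProPhenol (10 mol%), Ph3P=O (20 mol%), toluene, 0 °C
Reagents that add atoms: none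
Why: Zinc–ProPhenol catalysed asymmetric alkynylation gives clean 1,2‑addition to the enal; the ligand enantiomer is the one that delivers the alkynylzinc to the Si face (the sense of induction is to be confirmed on the first run; the mirror‑image ligand is used if it is reversed), which sets C‑6 as R.

**Step 4**
Reactants: 6 methyl (4R,5E)‑7‑(TBS‑oxy)‑4‑hydroxy‑6‑methylhept‑5‑en‑2‑ynoate; 7 formaldehyde
Product: 10 [(5R)‑5‑[(1E)‑3‑(TBS‑oxy)‑2‑methylprop‑1‑en‑1‑yl]‑4‑iodo‑2‑oxo‑2,5‑dihydrofuran‑3‑yl]methyl acetate, via iodo‑aldol adduct 8 (not isolated), via hydroxymethyl iodobutenolide 9 (not isolated)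
Conditions: MgI2 (2.5 equiv), 7 (gas, 3 equiv), CH2Cl2, 0 °C to rt; then Ac2O, pyridine, DMAP (cat.), 0 °C
Reagents that add atoms: magnesium diiodide, [Mg+2].[I-].[I-]; acetic anhydride, CC(=O)OC(C)=O
Why: Halo‑aldol (β‑iodo Baylis–Hillman type) reaction: iodide adds to the ynoate to give a β‑iodo allenolate that is hydroxymethylated at C‑11, iodide‑mediated E/Z equilibration lets the C‑6 alkoxide lactonise, and the primary alcohol is acetylated in the same flask; C‑6 is not touched.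

**Step 5**
Reactants: 11 propanal; 12 2,2‑dimethoxyacetaldehyde
Product: 13 (2S,3R)‑3‑hydroxy‑4,4‑dimethoxy‑2‑methylbutanal
Conditions: (S)‑α,α‑bis[3,5‑bis(trifluoromethyl)phenyl]‑2‑pyrrolidinemethanol (10 mol%), 12 (60% aq.), DMF, rt, slow addition of 11
Reagents that add atoms: none
Why: Enamine‑catalysed (proline‑type) cross‑aldol: the E‑enamine of propanal adds to the activated, non‑enolisable acceptor through a hydrogen‑bonded chair transition state, giving the anti (2S,3R) adduct in the same sense as L‑proline.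

**Step 6**
Reactants: 13 (2S,3R)‑3‑hydroxy‑4,4‑dimethoxy‑2‑methylbutanal
Product: 14 (2S,3R)‑3‑(TBS‑oxy)‑4,4‑dimethoxy‑2‑methylbutanal
Conditions: TBSOTf, 2,6‑lutidine, CH2Cl2, −78 °C
Reagents that add atoms: tert‑butyldimethylsilyl triflate, CC(C)(C)[Si](C)(C)OS(=O)(=O)C(F)(F)F
Why: Low‑temperature silylation of the β‑hydroxy aldehyde with a hindered base, which avoids retro‑aldol and epimerisation.

**Step 7**
Reactants: 14 (2S,3R)‑3‑(TBS‑oxy)‑4,4‑dimethoxy‑2‑methylbutanal; 15 ethyl diazoacetate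
Product: 16 ethyl (4S,5R)‑5‑(TBS‑oxy)‑6,6‑dimethoxy‑4‑methyl‑3‑oxohexanoate
Conditions: SnCl2 (10 mol%), CH2Cl2, rt
Reagents that add atoms: none
Why: Roskamp homologation: Lewis‑acid‑promoted addition of the diazo ester to the aldehyde and 1,2‑hydride shift with loss of N2 gives the β‑keto ester without epimerising the α‑stereocentre.

**Step 8**
Reactants: 16 ethyl (4S,5R)‑5‑(TBS‑oxy)‑6,6‑dimethoxy‑4‑methyl‑3‑oxohexanoate
Product: 17 ethyl (4S,5R)‑5‑(TBS‑oxy)‑4‑methyl‑3,6‑dioxohexanoate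
Conditions: TFA–H2O (9:1), CH2Cl2, 0 °C; used at once without chromatography
Reagents that add atoms: water, O
Why: Acid hydrolysis of the dimethyl acetal at 0 °C leaves the secondary TBS ether and the β‑keto ester intact; the keto aldehyde is used immediately to avoid intramolecular aldol or furan formation.

**Step 9**
Reactants: 10 [(5R)‑5‑[(1E)‑3‑(TBS‑oxy)‑2‑methylprop‑1‑en‑1‑yl]‑4‑iodo‑2‑oxo‑2,5‑dihydrofuran‑3‑yl]methyl acetate; 17 ethyl (4S,5R)‑5‑(TBS‑oxy)‑4‑methyl‑3,6‑dioxohexanoate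
Product: 18 ethyl (4S,5R,6S)‑6‑[(2R)‑4‑(acetoxymethyl)‑2‑[(1E)‑3‑(TBS‑oxy)‑2‑methylprop‑1‑en‑1‑yl]‑5‑oxo‑2,5‑dihydrofuran‑3‑yl]‑5‑(TBS‑oxy)‑6‑hydroxy‑4‑methyl‑3‑oxohexanoate
Conditions: CrCl2 (6 equiv), NiCl2 (2 mol%), DMSO, rt
Reagents that add atoms: none
Why: Nozaki–Hiyama–Kishi coupling: the vinylchromium species formed via nickel catalysis adds only to the aldehyde (ketone, esters and lactone are untouched), and Felkin–Anh attack anti to the α‑silyloxy group gives the 8,9‑anti (8S) carbinol.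

**Step 10**
Reactants: 18 (8S)‑carbinol as named in step 9; 19 methacrylic acid
Product: 20 ethyl (4S,5R,6R)‑6‑[(2R)‑4‑(acetoxymethyl)‑2‑[(1E)‑3‑(TBS‑oxy)‑2‑methylprop‑1‑en‑1‑yl]‑5‑oxo‑2,5‑dihydrofuran‑3‑yl]‑5‑(TBS‑oxy)‑4‑methyl‑6‑[(2‑methylprop‑2‑enoyl)oxy]‑3‑oxohexanoate
Conditions: PPh3, DIAD, toluene, 0 °C to rt
Reagents that add atoms: none
Why: Mitsunobu esterification displaces the oxyphosphonium ion by methacrylate in an SN2 step, so C‑8 is inverted to the required R configuration while the ester is installed (the far more acidic carboxylic acid outcompetes the β‑keto ester as pronucleophile).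

**Step 11**
Reactants: 20 methacrylate bis‑silyl ether as named in step 10
Product: 21 ethyl (4S,5R,6R)‑6‑[(2R)‑4‑(acetoxymethyl)‑2‑[(1E)‑3‑hydroxy‑2‑methylprop‑1‑en‑1‑yl]‑5‑oxo‑2,5‑dihydrofuran‑3‑yl]‑5‑(TBS‑oxy)‑4‑methyl‑6‑[(2‑methylprop‑2‑enoyl)oxy]‑3‑oxohexanoate
Conditions: HF·pyridine, pyridine, THF, 0 °C
Reagents that add atoms: none
Why: Fluoride desilylation is selective for the unhindered primary allylic TBS ether over the flanked secondary C‑9 TBS ether.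

**Step 12**
Reactants: 21 seco hydroxy β‑keto ester as named in step 11
Product: 22 12‑membered allyl β‑keto macrolactone, (4E,6R,8R,9R,10S), ring C16(=O)–O–C3H2–C4(Me)=C5H–C6–C7–C8(O‑methacryloyl)–C9(OTBS)–C10(Me)–C1(=O)–C2H2, fused at C6/C7 to the 13‑acetoxy butenolide
Conditions: ClBu2SnOSnBu2OH (10 mol%), toluene (1 mM), reflux, 4 Å molecular sieves, BHT
Reagents that add atoms: none
Why: Neutral distannoxane‑catalysed transesterification of the β‑keto ester (macrolactonisation at high dilution, ethanol trapped by sieves); the only free hydroxyl is the C‑3 OH, and no base is present that could epimerise C‑6.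

**Step 13**
Reactants: 22 12‑membered allyl β‑keto macrolactone
Product: 23 (4E,6R,8R,9R,10S)‑13‑acetoxy‑9‑(TBS‑oxy)‑8‑(methacryloyloxy)‑1‑oxogermacra‑4,7(11)‑dien‑12,6‑olide
Conditions: Pd(PPh3)4 (10 mol%), THF (2 mM), 25 to 40 °C
Reagents that add atoms: none
Why: Proposed new method: zerovalent palladium ionises the primary allylic C3–O bond of the macrolactone, the tethered β‑keto carboxylate loses CO2, and the ketone enolate formed regiospecifically at C‑2 recombines within the ion pair at the less hindered CH2 terminus (C‑3) of the syn 2‑methylallyl unit, so the ring contracts by two atoms to the ten‑membered carbocycle with the E‑4,5‑olefin retained and no stereocentre touched; the closest known reactions are the Tsuji–Saegusa decarboxylative allylation of open‑chain allyl β‑keto esters and palladium‑mediated macrocyclic allylic alkylation, neither of which has been shown as a transannular contraction to a medium carbocycle.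

**Step 14**
Reactants: 23 ring‑contracted silyl ether as named in step 13
Product: 24 (4E,6R,8R,9R,10S)‑13‑acetoxy‑9‑hydroxy‑8‑(methacryloyloxy)‑1‑oxogermacra‑4,7(11)‑dien‑12,6‑olide
Conditions: HF·pyridine, pyridine, THF, 0 °C to rt
Reagents that add atoms: none
Why: Buffered fluoride desilylation of the secondary TBS ether; the mildly acidic medium avoids retro‑aldol, β‑elimination and acyl migration.

**Step 15**
Reactants: 24 hydroxy dienolide as named in step 14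
Product: 25 (4R,5R,6S,8R,9R,10S)‑13‑acetoxy‑4,5‑epoxy‑9‑hydroxy‑8‑(methacryloyloxy)‑1‑oxogermacr‑7(11)‑en‑12,6‑olide (CNP0185951.1)
Conditions: mCPBA, NaHCO3, CH2Cl2, 0 °C
Reagents that add atoms: 3‑chloroperoxybenzoic acid, O=C(OO)c1cccc(Cl)c1
Why: Prilezhaev epoxidation: the peracid reacts only with the electron‑rich trisubstituted 4,5‑olefin (butenolide and methacrylate are electron‑poor) and attacks its outward π‑face in the conformer with H‑5 anti to H‑6, as in peracid epoxidations of 6,12‑germacranolides, giving the (4R,5R) epoxide.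

**Compound list**
1 | 2‑methylprop‑2‑en‑1‑ol | C=C(C)CO | starting material
2 | tert‑butyldimethyl[(2‑methylprop‑2‑en‑1‑yl)oxy]silane | C=C(C)CO[Si](C)(C)C(C)(C)C | intermediate
3 | acrolein | C=CC=O | starting material
4 | (2E)‑4‑(TBS‑oxy)‑3‑methylbut‑2‑enal | O=C/C=C(\C)CO[Si](C)(C)C(C)(C)C | intermediate
5 | methyl propiolate | C#CC(=O)OC | starting material
6 | methyl (4R,5E)‑7‑(TBS‑oxy)‑4‑hydroxy‑6‑methylhept‑5‑en‑2‑ynoate | COC(=O)C#C[C@H](O)/C=C(\C)CO[Si](C)(C)C(C)(C)C | intermediate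
7 | formaldehyde | C=O | starting material
8 | methyl (2E,4R,5E)‑7‑(TBS‑oxy)‑4‑hydroxy‑2‑(hydroxymethyl)‑3‑iodo‑6‑methylhepta‑2,5‑dienoate | COC(=O)/C(CO)=C(/I)[C@H](O)/C=C(\C)CO[Si](C)(C)C(C)(C)C | intermediate
9 | (5R)‑5‑[(1E)‑3‑(TBS‑oxy)‑2‑methylprop‑1‑en‑1‑yl]‑3‑(hydroxymethyl)‑4‑iodofuran‑2(5H)‑one | OCC1=C(I)[C@@H](/C=C(\C)CO[Si](C)(C)C(C)(C)C)OC1=O | intermediate
10 | [(5R)‑5‑[(1E)‑3‑(TBS‑oxy)‑2‑methylprop‑1‑en‑1‑yl]‑4‑iodo‑2‑oxo‑2,5‑dihydrofuran‑3‑yl]methyl acetate | CC(=O)OCC1=C(I)[C@@H](/C=C(\C)CO[Si](C)(C)C(C)(C)C)OC1=O | intermediate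
11 | propanal | CCC=O | starting material
12 | 2,2‑dimethoxyacetaldehyde | COC(OC)C=O | starting material
13 | (2S,3R)‑3‑hydroxy‑4,4‑dimethoxy‑2‑methylbutanal | O=C[C@@H](C)[C@@H](O)C(OC)OC | intermediate
14 | (2S,3R)‑3‑(TBS‑oxy)‑4,4‑dimethoxy‑2‑methylbutanal | O=C[C@@H](C)[C@@H](O[Si](C)(C)C(C)(C)C)C(OC)OC | intermediate
15 | ethyl diazoacetate | CCOC(=O)C=[N+]=[N-] | starting material
16 | ethyl (4S,5R)‑5‑(TBS‑oxy)‑6,6‑dimethoxy‑4‑methyl‑3‑oxohexanoate | CCOC(=O)CC(=O)[C@@H](C)[C@@H](O[Si](C)(C)C(C)(C)C)C(OC)OC | intermediate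
17 | ethyl (4S,5R)‑5‑(TBS‑oxy)‑4‑methyl‑3,6‑dioxohexanoate | CCOC(=O)CC(=O)[C@@H](C)[C@@H](O[Si](C)(C)C(C)(C)C)C=O | intermediate
18 | ethyl (4S,5R,6S)‑6‑[(2R)‑4‑(acetoxymethyl)‑2‑[(1E)‑3‑(TBS‑oxy)‑2‑methylprop‑1‑en‑1‑yl]‑5‑oxo‑2,5‑dihydrofuran‑3‑yl]‑5‑(TBS‑oxy)‑6‑hydroxy‑4‑methyl‑3‑oxohexanoate | CCOC(=O)CC(=O)[C@@H](C)[C@@H](O[Si](C)(C)C(C)(C)C)[C@@H](O)C1=C(COC(C)=O)C(=O)O[C@@H]1/C=C(\C)CO[Si](C)(C)C(C)(C)C | intermediate
19 | methacrylic acid | C=C(C)C(=O)O | starting material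
20 | ethyl (4S,5R,6R)‑6‑[(2R)‑4‑(acetoxymethyl)‑2‑[(1E)‑3‑(TBS‑oxy)‑2‑methylprop‑1‑en‑1‑yl]‑5‑oxo‑2,5‑dihydrofuran‑3‑yl]‑5‑(TBS‑oxy)‑4‑methyl‑6‑[(2‑methylprop‑2‑enoyl)oxy]‑3‑oxohexanoate | CCOC(=O)CC(=O)[C@@H](C)[C@@H](O[Si](C)(C)C(C)(C)C)[C@H](OC(=O)C(C)=C)C1=C(COC(C)=O)C(=O)O[C@@H]1/C=C(\C)CO[Si](C)(C)C(C)(C)C | intermediate
21 | ethyl (4S,5R,6R)‑6‑[(2R)‑4‑(acetoxymethyl)‑2‑[(1E)‑3‑hydroxy‑2‑methylprop‑1‑en‑1‑yl]‑5‑oxo‑2,5‑dihydrofuran‑3‑yl]‑5‑(TBS‑oxy)‑4‑methyl‑6‑[(2‑methylprop‑2‑enoyl)oxy]‑3‑oxohexanoate | CCOC(=O)CC(=O)[C@@H](C)[C@@H](O[Si](C)(C)C(C)(C)C)[C@H](OC(=O)C(C)=C)C1=C(COC(C)=O)C(=O)O[C@@H]1/C=C(\C)CO | intermediate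
22 | 12‑membered allyl β‑keto macrolactone, (4E,6R,8R,9R,10S), O3–C16 lactone of the 2‑carboxy‑2,3‑seco acid, 9‑OTBS, 8‑O‑methacryloyl, 13‑OAc, 6,12‑olide | O=C1CC(=O)[C@@H](C)[C@@H](O[Si](C)(C)C(C)(C)C)[C@H](OC(=O)C(C)=C)C2=C(COC(C)=O)C(=O)O[C@@H]2/C=C(\C)CO1 | intermediate
23 | (4E,6R,8R,9R,10S)‑13‑acetoxy‑9‑(TBS‑oxy)‑8‑(methacryloyloxy)‑1‑oxogermacra‑4,7(11)‑dien‑12,6‑olide | C=C(C)C(=O)O[C@@H]1C2=C(COC(C)=O)C(=O)O[C@@H]2/C=C(\C)CCC(=O)[C@@H](C)[C@H]1O[Si](C)(C)C(C)(C)C | intermediate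
24 | (4E,6R,8R,9R,10S)‑13‑acetoxy‑9‑hydroxy‑8‑(methacryloyloxy)‑1‑oxogermacra‑4,7(11)‑dien‑12,6‑olide | C=C(C)C(=O)O[C@@H]1C2=C(COC(C)=O)C(=O)O[C@@H]2/C=C(\C)CCC(=O)[C@@H](C)[C@H]1O | intermediate
25 | (4R,5R,6S,8R,9R,10S)‑13‑acetoxy‑4,5‑epoxy‑9‑hydroxy‑8‑(methacryloyloxy)‑1‑oxogermacr‑7(11)‑en‑12,6‑olide | C=C(C)C(=O)O[C@@H]1C2=C(COC(C)=O)C(=O)O[C@@H]2[C@H]2O[C@]2(C)CCC(=O)[C@@H](C)[C@H]1O | target

**Step count and risks**
Total steps: 15. Longest linear sequence: 11 (steps 1–4 or 5–8, then 9–15).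

Most likely to fail:

1. Step 13 (the new ring contraction). The enolate may instead deprotonate the acidic C‑6 H next to the π‑allyl unit and give a dienyl lactone plus methyl ketone. It may also attack C‑5 to give an eight‑membered ring, or the C‑13 allylic acetate may ionise. Fallback with known chemistry, from 21 back to 23: acylate the C‑3 hydroxyl of 21 with methyl chloroformate/pyridine to the allylic methyl carbonate F1. Treat F1 with Pd(PPh3)4 at high dilution; the liberated methoxide deprotonates the β‑keto ester and the stabilised enolate closes the ring at C‑3 (Tsuji–Trost macrocyclisation), giving the ten‑membered 2‑ethoxycarbonyl ketone F2. Transesterify F2 with allyl alcohol (ClBu2SnOSnBu2OH, toluene, reflux) to the allyl ester F3, and remove the ester by deallylation–decarboxylation with Pd(PPh3)4/morpholine to reach 23.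

2. Step 4 (iodo‑aldol/lactonisation on a free allylic‑propargylic carbinol). Risks are the wrong olefin geometry for lactonisation and ionisation at C‑6. Fallback from 4 back to 10: alkynylate 4 with propargyl acetate under the zinc–ProPhenol conditions using the enantiomeric ligand to give the (S)‑propargylic alcohol F4. Convert F4 to the methyl carbonate F5 (ClCO2Me, pyridine). Carbonylate F5 with a zerovalent palladium catalyst (Pd(OAc)2/PPh3, CO, MeOH) by anti SN2′ substitution to the axially chiral allenoate F6. Iodolactonise F6 (I2, MeCN–H2O); the ester oxygen attacks C‑6 anti to iodine, which transfers axial to central chirality and gives (R)‑10.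

3. Step 15 (facial selectivity of the epoxidation). If the peracid delivers the (4S,5S) epoxide, the fallback from 24 back to 25 is the halohydrin route, which places oxygen on the opposite face. NBS in aqueous THF gives the bromohydrin F7 (bromonium ion on the accessible face, water anti at the tertiary C‑4). K2CO3 in MeOH‑free THF (or Ag2O) then closes the epoxide with inversion at C‑5 to give 25.

**Further compounds**
F1 | step 13 | methyl carbonate of 21 at the C‑3 hydroxyl | CCOC(=O)CC(=O)[C@@H](C)[C@@H](O[Si](C)(C)C(C)(C)C)[C@H](OC(=O)C(C)=C)C1=C(COC(C)=O)C(=O)O[C@@H]1/C=C(\C)COC(=O)OC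
F2 | step 13 | ethyl (4E,6R,8R,9R,10S)‑13‑acetoxy‑9‑(TBS‑oxy)‑8‑(methacryloyloxy)‑1‑oxogermacra‑4,7(11)‑dien‑12,6‑olide‑2‑carboxylate (C‑2 epimers) | C=C(C)C(=O)O[C@@H]1C2=C(COC(C)=O)C(=O)O[C@@H]2/C=C(\C)CC(C(=O)OCC)C(=O)[C@@H](C)[C@H]1O[Si](C)(C)C(C)(C)C
F3 | step 13 | allyl ester analogue of F2 | C=C(C)C(=O)O[C@@H]1C2=C(COC(C)=O)C(=O)O[C@@H]2/C=C(\C)CC(C(=O)OCC=C)C(=O)[C@@H](C)[C@H]1O[Si](C)(C)C(C)(C)C
F4 | step 4 | (4S,5E)‑7‑(TBS‑oxy)‑4‑hydroxy‑6‑methylhept‑5‑en‑2‑yn‑1‑yl acetate | CC(=O)OCC#C[C@@H](O)/C=C(\C)CO[Si](C)(C)C(C)(C)C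
F5 | step 4 | (4S,5E)‑7‑(TBS‑oxy)‑4‑[(methoxycarbonyl)oxy]‑6‑methylhept‑5‑en‑2‑yn‑1‑yl acetate | CC(=O)OCC#C[C@@H](OC(=O)OC)/C=C(\C)CO[Si](C)(C)C(C)(C)C
F6 | step 4 | methyl (Ra,5E)‑2‑(acetoxymethyl)‑7‑(TBS‑oxy)‑6‑methylhepta‑2,3,5‑trienoate | COC(=O)C(COC(C)=O)=[C@]=C/C=C(\C)CO[Si](C)(C)C(C)(C)C
F7 | step 15 | (4R,5S,6S,8R,9R,10S)‑13‑acetoxy‑5‑bromo‑4,9‑dihydroxy‑8‑(methacryloyloxy)‑1‑oxogermacr‑7(11)‑en‑12,6‑olide | C=C(C)C(=O)O[C@@H]1C2=C(COC(C)=O)C(=O)O[C@@H]2[C@H](Br)[C@](C)(O)CCC(=O)[C@@H](C)[C@H]1O
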